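A drain time of 0.320 h, read from the first two theta readings, is the number to get right here: τ, the drain time, is the time constant with which the complex with one exchanged would leave if nothing fed it.

common to all: starting complex 0.80 M
- theta: incoming ligand 0.80 M; the very flask that is asked about, followed so far
- epsilon: incoming ligand 0.40 M; run made earlier
- flask: incoming ligand 0.800 M; time 50 h

| run | time / h | complex with one exchanged / % |
|---|---|---|
| theta | 0.167 | 7.1 |
| theta | 0.667 | 13.6 |
| theta | 3.00 | 5.2 |
| theta | 15.0 | 1.9 |
| epsilon | 0.500 | 7.8 |
| epsilon | 2.50 | 5.1 |
| epsilon | 10.0 | 1.8 |
| epsilon | 48.0 | 1.4 |

(standard deviation of a reading: 0.5 percentage points)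

1. the best time, 50 h at the latest, for complex with one exchanged
2. the amount of complex with one exchanged, in percent of the starting complex charged, at that time

Treat that complex as a tank, fed by the first exchange with a pseudo-first-order constant a. Freeze the feed and the level climbs towards the plateau aτ. The climb's relative speed, falling as exp(−t/τ)/τ, meets the fading of the feed, taken as a, at t_p = τ ln(1/(aτ)).

So which readings count? The first theta reading, taken as a straight climb from zero, gives a = 0.425 /h, and the second, taken near the plateau, gives aτ. The scatter is 7.04 % of the first reading, and t_p shifts by about that share. The larger second reading moves it less, and the late readings don't enter. My reckoning is therefore t_p = 0.638 h, give or take 0.0449 h, with a height near the reading of 13.6 %.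

The forecast comes later, at 0.8 h (range 0.5 h to 1.2 h), with 14.2 % (range 13.3 % to 16 %): “Nothing suggests a late rise”.

| | time | height |
|---|---|---|
| my reckoning | 0.638 h | 13.6 % |
| forecast | 0.8 h | 14.2 % |
| flask | 0.631 h | 14.0 % |

    starting complex + incoming ligand → leaving ligand + complex with one exchanged (k = 0.842 /M/h)
    complex with one exchanged + incoming ligand → leaving ligand + complex with two exchanged (k = 0.734 /M/h)
    complex with two exchanged + incoming ligand → leaving ligand + complex with three exchanged (k = 1.50 /M/h)
    complex with three exchanged + incoming ligand → leaving ligand + complex with four exchanged (k = 0.121 /M/h)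
    complex with one exchanged ⇌ isomer of the product (K = 24.3, k = 1.95 /h)
    crystals ⇌ complex with one exchanged, rate k6*(cs6 - [complex with one exchanged]) while solid is left; crystals form when [complex with one exchanged] > cs6 (solubility = 0.240 M, k = 3.76 /h)

Now take the neighbouring flask with 2.0 M of incoming ligand. The first step is first order in that ligand, so a becomes 1.06 /h, and with τ frozen you reckon a plateau of 34.0 %. That neighbouring flask reaches 23.3 %, lower, as if its drain time were 0.220 h.

(All runs were computed with constants of no real substance, noise included.)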